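**Plan**
1. Numbering: cembrane numbering is used throughout (ring C1–C14, C1 carries the isopropyl group, C18 is the ester carbon on C4, C19 and C20 are the methyls on C8 and C12). Cuts: C9–C10 (ring closure), C4–C18 (from CO), then C6–C7, C5–C6, C12–C13, C2–C3 and C1–C14 of the open chain; the C2, C6 and C13 ketones are carried as carbinols.
2. Enabling feature: C9–C10 is the central bond of the 1,5-diene C7=C8–C9–C10–C11=C12 of the fourteen-membered ring. C9 and C10 are both allylic and both γ-carbons of the C6 and C13 enones, so they have like (donor) polarity. C9 therefore stays a donor through a temporary phenylsulfonyl group, and C10 is reversed to an acceptor as the (Z)-allylic bromide.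
3. Forward: Evans allylation, propargylation of the C2 aldehyde, two Nozaki–Hiyama–Kishi couplings (C10–C12 unit, then C7–C9 unit), sulfone-carbanion closure to a fourteen-membered dienyne, desulfonylation, cyclocarbonylation of C4≡C5 through the C2 hydroxyl (temporary lactone), then lactone opening, methylation and triple oxidation.
4. Stereochemistry: C1 (R) from the (R)-benzyloxazolidinone allylation. 11Z and 7E come from (Z)-3-iodobut-2-en-1-ol and (E)-3-iodo-2-methylprop-2-en-1-ol and are never engaged as allyl-metal species. 4E comes from syn addition across the ring alkyne.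

Key step: step 15

Remark: the carbinol carbons C2, C6 and C13 (and the sulfonyl-bearing C9 of 21) are temporary stereocentres; each is carried as a mixture of epimers and drawn without configuration, because all are erased before the target.
Remark: (E)-3-iodo-2-methylprop-2-en-1-ol and (Z)-3-iodobut-2-en-1-ol are taken as purchasable alkenyl iodides.

**Route**

Step 1
Reactants: 1 (E)-3-iodo-2-methylprop-2-en-1-ol
Product: 3 (E)-[(3-iodo-2-methylprop-2-en-1-yl)sulfonyl]benzene, via allylic mesylate 2 (not isolated)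
Conditions: MsCl, Et3N, CH2Cl2, −20 °C; then PhSO2Na, NaI (cat.), DMF, rt
Reagents that add atoms: sodium benzenesulfinate, [Na+].[O-]S(=O)c1ccccc1
Why: Mesylation followed by SN2 S-alkylation of the sulfinate (sulfone synthesis from an allylic sulfonate) should leave the alkenyl iodide and its E geometry untouched.

Step 2
Reactants: 4 (R)-4-benzyl-3-(3-methylbutanoyl)oxazolidin-2-one; 5 allyl iodide
Product: 6 (R)-4-benzyl-3-[(2R)-2-(propan-2-yl)pent-4-enoyl]oxazolidin-2-one
Conditions: NaN(SiMe3)2, THF, −78 °C; then 5, −78 → −45 °C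
Reagents that add atoms: none
Why: Evans asymmetric alkylation, in which the chelated sodium Z-enolate is allylated on the face opposite the benzyl group, should set C1 as R.

Step 3
Reactants: 6
Product: 7 (2R)-2-(propan-2-yl)pent-4-en-1-ol
Conditions: LiBH4, H2O (1 equiv), Et2O, 0 °C
Reagents that add atoms: none
Why: Reductive cleavage of the N-acyl oxazolidinone by LiBH4 should give the primary alcohol without touching the α-stereocentre or the alkene.

Step 4
Reactants: 7
Product: 8 (2R)-2-(propan-2-yl)pent-4-enal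
Conditions: Dess–Martin periodinane, NaHCO3, CH2Cl2, 0 °C → rt; used crude
Reagents that add atoms: none
Why: Dess–Martin oxidation under buffered, non-basic conditions should give the α-branched aldehyde without epimerisation at C1.

Step 5
Reactants: 8; 9 propargyl bromide
Product: 10 (5R)-5-(propan-2-yl)oct-7-en-1-yn-4-ol
Conditions: Zn dust, THF/sat. aq. NH4Cl, 0 °C
Reagents that add atoms: none
Why: Zinc-mediated Barbier propargylation (allenylzinc, SE2′) should give the homopropargylic alcohol; the new C2 carbinol (Felkin–Anh-biased mixture) is later oxidised.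

Step 6
Reactants: 10
Product: 11 (5R)-5-(propan-2-yl)oct-7-en-1-yn-4-yl pivalate
Conditions: PivCl, pyridine, DMAP (cat.), CH2Cl2, rt → 40 °C
Reagents that add atoms: pivaloyl chloride, CC(C)(C)C(=O)Cl
Why: DMAP-catalysed acylation installs a pivalate that has no acidic α-hydrogen, should survive the organometallic and amide-base steps, and is cleaved later by the hydride that removes the sulfone.

Step 7
Reactants: 11
Product: 12 (3R)-1-oxo-3-(propan-2-yl)hept-6-yn-4-yl pivalate
Conditions: OsO4 (2 mol %), NaIO4, 2,6-lutidine, dioxane/H2O, rt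
Reagents that add atoms: sodium periodate, [Na+].[O-]I(=O)(=O)=O (oxygen relayed through catalytic OsO4)
Why: Lemieux–Johnson oxidative cleavage (dihydroxylation, then glycol cleavage) should convert the terminal alkene into the C13 aldehyde while the terminal alkyne stays inert to OsO4.

Step 8
Reactants: 12; 13 (Z)-3-iodobut-2-en-1-ol
Product: 14 (2Z,6R)-1,4-dihydroxy-3-methyl-6-(propan-2-yl)dec-2-en-9-yn-7-yl pivalate
Conditions: CrCl2, NiCl2 (1 mol %), DMSO, rt
Reagents that add atoms: none
Why: Nozaki–Hiyama–Kishi coupling, in which the trisubstituted alkenylchromium species adds to the aldehyde with retention of the Z geometry (the future 11Z) and tolerates the free hydroxyl, the pivalate and the alkyne C–H; C13 forms as an epimer mixture.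

Step 9
Reactants: 14
Product: 15 (2Z,6R)-1,4-bis(tert-butyldimethylsilyloxy)-3-methyl-6-(propan-2-yl)dec-2-en-9-yn-7-yl pivalate
Conditions: TBSOTf, 2,6-lutidine, CH2Cl2, −78 → 0 °C
Reagents that add atoms: tert-butyldimethylsilyl trifluoromethanesulfonate, CC(C)(C)[Si](C)(C)OS(=O)(=O)C(F)(F)F
Why: Silyl ether formation at both hydroxyls removes the acidic O–H groups before the acetylide and carbanion steps.

Step 10
Reactants: 15
Product: 16 (6R,9Z)-8,11-bis(tert-butyldimethylsilyloxy)-9-methyl-1-oxo-6-(propan-2-yl)undec-9-en-2-yn-5-yl pivalate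
Conditions: n-BuLi (1.05 equiv), THF, −78 °C; DMF, −78 → −20 °C; poured into cold aq. KH2PO4
Reagents that add atoms: N,N-dimethylformamide, CN(C)C=O
Why: Formylation of the lithium acetylide with DMF and inverse quench into phosphate buffer is the standard route to ynals and adds C6 at the aldehyde level.

Step 11
Reactants: 16; 3
Product: 17 (2E,9R,12Z)-11,14-bis(tert-butyldimethylsilyloxy)-4-hydroxy-2,12-dimethyl-1-(phenylsulfonyl)-9-(propan-2-yl)tetradeca-2,12-dien-5-yn-8-yl pivalate
Conditions: CrCl2, NiCl2 (1 mol %), DMSO/THF, rt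
Reagents that add atoms: none
Why: A second Nozaki–Hiyama–Kishi coupling should add the E-alkenyl unit 1,2 to the ynal with retention of geometry (the future 7E), the non-basic alkenylchromium reagent leaving the acidic allylic sulfone untouched.

Step 12
Reactants: 17
Product: 18 (2E,9R,12Z)-4,11,14-tris(tert-butyldimethylsilyloxy)-2,12-dimethyl-1-(phenylsulfonyl)-9-(propan-2-yl)tetradeca-2,12-dien-5-yn-8-yl pivalate
Conditions: TBSOTf, 2,6-lutidine, CH2Cl2, −78 °C
Reagents that add atoms: tert-butyldimethylsilyl trifluoromethanesulfonate, CC(C)(C)[Si](C)(C)OS(=O)(=O)C(F)(F)F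
Why: Silyl ether formation masks the C6 hydroxyl so that no alkoxide competes in the ring closure.

Step 13
Reactants: 18
Product: 19 (2E,9R,12Z)-4,11-bis(tert-butyldimethylsilyloxy)-14-hydroxy-2,12-dimethyl-1-(phenylsulfonyl)-9-(propan-2-yl)tetradeca-2,12-dien-5-yn-8-yl pivalate
Conditions: HF·pyridine, pyridine, THF, 0 °C
Reagents that add atoms: none
Why: Buffered HF·pyridine should cleave the primary allylic silyl ether much faster than the two hindered secondary ones (selective desilylation).

Step 14
Reactants: 19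
Product: 20 (2E,9R,12Z)-14-bromo-4,11-bis(tert-butyldimethylsilyloxy)-2,12-dimethyl-1-(phenylsulfonyl)-9-(propan-2-yl)tetradeca-2,12-dien-5-yn-8-yl pivalate
Conditions: CBr4, PPh3, CH2Cl2, 0 °C
Reagents that add atoms: carbon tetrabromide, BrC(Br)(Br)Br
Why: Appel bromination converts the primary allylic alcohol into the bromide by SN2 at the oxyphosphonium stage, without allylic transposition or loss of the Z geometry.

Step 15
Reactants: 20
Product: 21 (1R,7E,11Z)-6,13-bis(tert-butyldimethylsilyloxy)-9-(phenylsulfonyl)-2-(pivaloyloxy)-18-norcembra-7,11-dien-4-yne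
Conditions: NaN(SiMe3)2 (1.2 equiv), THF, 2 mM final concentration, −78 → −20 °C, 20 added over 6 h by syringe pump
Reagents that add atoms: none
Why: Deprotonation α to the sulfone gives the allylic sulfonyl carbanion localised at C9, which displaces bromide from the primary allylic carbon C10 in an intramolecular SN2 reaction. The closest known reaction type is the sulfone-carbanion (Julia-type) alkylation of an allylic halide used to close cembranoid rings at a 1,5-diene. The fourteen-membered carbocycle closes in the 14-exo-tet mode. The only new stereocentre, the sulfonyl-bearing C9, is not controlled and is erased in step 16. The step needs α- over γ-alkylation of the allyl sulfone anion (secured by the sulfonyl group), SN2 over SN2′ attack (C10 is primary, C12 fully substituted), and ring closure over oligomerisation and over loss of the C6 silyloxy group (secured by high dilution and low temperature). Because C11=C12 and C7=C8 never become part of an allyl-metal or π-allyl species, the 11Z and 7E geometries should be carried through unchanged.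

Step 16
Reactants: 21
Product: 22 (1R,7E,11Z)-6,13-bis(tert-butyldimethylsilyloxy)-18-norcembra-7,11-dien-4-yn-2-ol
Conditions: PdCl2(dppp) (10 mol %), LiBHEt3 (6 equiv), THF, 0 °C → rt
Reagents that add atoms: none
Why: Palladium-catalysed reductive desulfonylation of the allylic sulfone (hydride capture of the π-allylpalladium unit at C9, the terminus remote from the branched, oxygenated C6) should restore C9 as CH2 with 7E in place, while excess hydride cleaves the pivalate and frees the C2 hydroxyl.

Step 17
Reactants: 22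
Product: 23 (1R,4E,7E,11Z)-6,13-bis(tert-butyldimethylsilyloxy)cembra-4,7,11-trieno-18,2-lactone
Conditions: PdCl2 (10 mol %), PPh3 (20 mol %), SnCl2 (10 mol %), CO (7 atm), MeCN, 70 °C
Reagents that add atoms: carbon monoxide, [C-]#[O+]
Why: Palladium-catalysed cyclocarbonylation of a homopropargylic alcohol, in which the alkoxycarbonyl-palladium unit formed at the C2 oxygen adds syn and 5-exo across the ring alkyne and protonolysis with retention gives the E-alkylidene lactone, placing C18 on C4 and fixing 4E.

Step 18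
Reactants: 23
Product: 24 (1R,4E,7E,11Z)-6,13-dihydroxycembra-4,7,11-trieno-18,2-lactone
Conditions: HF·pyridine, THF, 0 °C → rt
Reagents that add atoms: none
Why: Fluoride-mediated cleavage of both secondary silyl ethers under mildly acidic conditions should leave the alkylidene lactone intact.

Step 19
Reactants: 24
Product: 26 methyl (1R,4E,7E,11Z)-2,6,13-trihydroxycembra-4,7,11-trien-18-oate, via potassium hydroxy-carboxylate 25 (not isolated)
Conditions: KOH (1.05 equiv), THF/H2O, 0 °C; concentrate; MeI, DMF, 0 °C → rt; used at once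
Reagents that add atoms: potassium hydroxide, [K+].[OH-]; iodomethane, CI
Why: Saponification of the lactone and O-alkylation of the carboxylate salt (ester formation under neutral conditions) should give the γ-hydroxy methyl ester without the acid that would reclose the lactone.

Step 20
Reactants: 26
Product: 27 methyl sarcoate, methyl (1R,4E,7E,11Z)-2,6,13-trioxocembra-4,7,11-trien-18-oate
Conditions: Dess–Martin periodinane (5 equiv), NaHCO3, CH2Cl2, 0 °C → rt
Reagents that add atoms: none
Why: Dess–Martin oxidation of the three secondary carbinols should give the C2, C6 and C13 ketones under non-basic conditions that spare the C1 stereocentre, the acidic C3 methylene and the 11Z enone.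

**Compound list**
1 | (E)-3-iodo-2-methylprop-2-en-1-ol | OC/C(C)=C/I | starting material
2 | (E)-3-iodo-2-methylprop-2-en-1-yl methanesulfonate | CS(=O)(=O)OC/C(C)=C/I | intermediate
3 | (E)-[(3-iodo-2-methylprop-2-en-1-yl)sulfonyl]benzene | O=S(=O)(C/C(C)=C/I)c1ccccc1 | intermediate
4 | (R)-4-benzyl-3-(3-methylbutanoyl)oxazolidin-2-one | CC(C)CC(=O)N1[C@H](Cc2ccccc2)COC1=O | starting material
5 | allyl iodide | C=CCI | starting material
6 | (R)-4-benzyl-3-[(2R)-2-(propan-2-yl)pent-4-enoyl]oxazolidin-2-one | C=CC[C@H](C(C)C)C(=O)N1[C@H](Cc2ccccc2)COC1=O | intermediate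
7 | (2R)-2-(propan-2-yl)pent-4-en-1-ol | C=CC[C@H](C(C)C)CO | intermediate
8 | (2R)-2-(propan-2-yl)pent-4-enal | C=CC[C@H](C(C)C)C=O | intermediate
9 | propargyl bromide | C#CCBr | starting material
10 | (5R)-5-(propan-2-yl)oct-7-en-1-yn-4-ol | C=CC[C@H](C(C)C)C(O)CC#C | intermediate
11 | (5R)-5-(propan-2-yl)oct-7-en-1-yn-4-yl pivalate | C=CC[C@H](C(C)C)C(CC#C)OC(=O)C(C)(C)C | intermediate
12 | (3R)-1-oxo-3-(propan-2-yl)hept-6-yn-4-yl pivalate | O=CC[C@H](C(C)C)C(CC#C)OC(=O)C(C)(C)C | intermediate
13 | (Z)-3-iodobut-2-en-1-ol | OC/C=C(/C)I | starting material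
14 | (2Z,6R)-1,4-dihydroxy-3-methyl-6-(propan-2-yl)dec-2-en-9-yn-7-yl pivalate | OC/C=C(/C)C(O)C[C@H](C(C)C)C(CC#C)OC(=O)C(C)(C)C | intermediate
15 | (2Z,6R)-1,4-bis(tert-butyldimethylsilyloxy)-3-methyl-6-(propan-2-yl)dec-2-en-9-yn-7-yl pivalate | CC(C)(C)[Si](C)(C)OC/C=C(/C)C(O[Si](C)(C)C(C)(C)C)C[C@H](C(C)C)C(CC#C)OC(=O)C(C)(C)C | intermediate
16 | (6R,9Z)-8,11-bis(tert-butyldimethylsilyloxy)-9-methyl-1-oxo-6-(propan-2-yl)undec-9-en-2-yn-5-yl pivalate | CC(C)(C)[Si](C)(C)OC/C=C(/C)C(O[Si](C)(C)C(C)(C)C)C[C@H](C(C)C)C(CC#CC=O)OC(=O)C(C)(C)C | intermediate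
17 | (2E,9R,12Z)-11,14-bis(tert-butyldimethylsilyloxy)-4-hydroxy-2,12-dimethyl-1-(phenylsulfonyl)-9-(propan-2-yl)tetradeca-2,12-dien-5-yn-8-yl pivalate | CC(C)(C)[Si](C)(C)OC/C=C(/C)C(O[Si](C)(C)C(C)(C)C)C[C@H](C(C)C)C(CC#CC(O)/C=C(\C)CS(=O)(=O)c1ccccc1)OC(=O)C(C)(C)C | intermediate
18 | (2E,9R,12Z)-4,11,14-tris(tert-butyldimethylsilyloxy)-2,12-dimethyl-1-(phenylsulfonyl)-9-(propan-2-yl)tetradeca-2,12-dien-5-yn-8-yl pivalate | CC(C)(C)[Si](C)(C)OC/C=C(/C)C(O[Si](C)(C)C(C)(C)C)C[C@H](C(C)C)C(CC#CC(O[Si](C)(C)C(C)(C)C)/C=C(\C)CS(=O)(=O)c1ccccc1)OC(=O)C(C)(C)C | intermediate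
19 | (2E,9R,12Z)-4,11-bis(tert-butyldimethylsilyloxy)-14-hydroxy-2,12-dimethyl-1-(phenylsulfonyl)-9-(propan-2-yl)tetradeca-2,12-dien-5-yn-8-yl pivalate | OC/C=C(/C)C(O[Si](C)(C)C(C)(C)C)C[C@H](C(C)C)C(CC#CC(O[Si](C)(C)C(C)(C)C)/C=C(\C)CS(=O)(=O)c1ccccc1)OC(=O)C(C)(C)C | intermediate
20 | (2E,9R,12Z)-14-bromo-4,11-bis(tert-butyldimethylsilyloxy)-2,12-dimethyl-1-(phenylsulfonyl)-9-(propan-2-yl)tetradeca-2,12-dien-5-yn-8-yl pivalate | BrC/C=C(/C)C(O[Si](C)(C)C(C)(C)C)C[C@H](C(C)C)C(CC#CC(O[Si](C)(C)C(C)(C)C)/C=C(\C)CS(=O)(=O)c1ccccc1)OC(=O)C(C)(C)C | intermediate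
21 | (1R,7E,11Z)-6,13-bis(tert-butyldimethylsilyloxy)-9-(phenylsulfonyl)-2-(pivaloyloxy)-18-norcembra-7,11-dien-4-yne | C1/C=C(/C)C(O[Si](C)(C)C(C)(C)C)C[C@H](C(C)C)C(OC(=O)C(C)(C)C)CC#CC(O[Si](C)(C)C(C)(C)C)/C=C(\C)C1S(=O)(=O)c2ccccc2 | intermediate
22 | (1R,7E,11Z)-6,13-bis(tert-butyldimethylsilyloxy)-18-norcembra-7,11-dien-4-yn-2-ol | C1/C=C(/C)C(O[Si](C)(C)C(C)(C)C)C[C@H](C(C)C)C(O)CC#CC(O[Si](C)(C)C(C)(C)C)/C=C(\C)C1 | intermediate
23 | (1R,4E,7E,11Z)-6,13-bis(tert-butyldimethylsilyloxy)cembra-4,7,11-trieno-18,2-lactone | C1/C=C(/C)C(O[Si](C)(C)C(C)(C)C)C[C@H](C(C)C)C2C/C(C(=O)O2)=C\C(O[Si](C)(C)C(C)(C)C)/C=C(\C)C1 | intermediate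
24 | (1R,4E,7E,11Z)-6,13-dihydroxycembra-4,7,11-trieno-18,2-lactone | C1/C=C(/C)C(O)C[C@H](C(C)C)C2C/C(C(=O)O2)=C\C(O)/C=C(\C)C1 | intermediate
25 | potassium (1R,4E,7E,11Z)-2,6,13-trihydroxycembra-4,7,11-trien-18-oate | C1/C=C(/C)C(O)C[C@H](C(C)C)C(O)C/C(C(=O)[O-])=C\C(O)/C=C(\C)C1.[K+] | intermediate
26 | methyl (1R,4E,7E,11Z)-2,6,13-trihydroxycembra-4,7,11-trien-18-oate | C1/C=C(/C)C(O)C[C@H](C(C)C)C(O)C/C(C(=O)OC)=C\C(O)/C=C(\C)C1 | intermediate
27 | methyl sarcoate, methyl (1R,4E,7E,11Z)-2,6,13-trioxocembra-4,7,11-trien-18-oate | COC(=O)/C1=C/C(=O)/C=C(\C)CC/C=C(/C)C(=O)C[C@H](C(C)C)C(=O)C1 | target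

**Totals**
Total step count: 20. Longest linear sequence: 19 steps (steps 2–20, from 4 to 27).

**Steps most likely to fail, with fallbacks**

Step 15. The sulfonyl carbanion may expel the C6 silyloxy group by 1,4-elimination, or chains may couple with one another faster than the ring closes. The closure would then be moved from an SN2 displacement to a palladium-templated allylation. Setting out from 19, the primary alcohol would be converted (ClCO2Me, pyridine) into the allylic methyl carbonate F1. The sulfonyl carbanion, pre-formed with NaN(SiMe3)2 at −78 °C, would be added slowly to Pd(PPh3)4/dppe in THF at 40 °C. The π-allylpalladium unit generated at C10–C12 should be trapped at its unsubstituted terminus C10 by the tethered carbanion (Tsuji–Trost macrocyclisation), which returns to the route at 21. The faster electrophile shortens the lifetime of the free carbanion. Syn–anti exchange of the π-allyl unit, the only way to lose 11Z, would need a tertiary σ-allylpalladium at C12.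

Step 17. The allylic and propargylic silyl ethers may ionise in the Lewis-acidic chloride medium, or the hindered ring alkyne may resist insertion. C18 would then be brought in through a silicon tether. Setting out from 22, silylation with (Me2HSi)2NH should give the dimethylsilyl ether F2. H2PtCl6-catalysed intramolecular syn hydrosilylation (5-exo-dig) should give the cyclic alkenylsiloxane F3. Iododesilylation with N-iodosuccinimide in (CF3)2CHOH, with retention, followed by aqueous work-up, should give the hydroxy alkenyl iodide F4. Carbonylative lactonisation (Pd(PPh3)4, CO 1 atm, Et3N, MeCN) then closes the lactone and returns at 23 with the same 4E geometry.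

Step 11. The ynal 16 may decompose (loss of the pivalate across C2–C3, polymerisation) before the alkenylchromium reagent adds. The roles of the partners would then be exchanged so that no ynal is needed. Setting out from 15, the terminal alkyne would be converted (N-iodosuccinimide, AgNO3, acetone) into the iodoalkyne F5. Alkenyl iodide 3 would be formylated (Pd(PPh3)4, CO, Bu3SnH) to the enal (E)-3-methyl-4-(phenylsulfonyl)but-2-enal F6. CrCl2-mediated addition of the alkynylchromium species from F5 to F6 should give the same propargylic alcohol and return at 17.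

Further compounds
F1 | step 15 | allylic methyl carbonate of 19 | COC(=O)OC/C=C(/C)C(O[Si](C)(C)C(C)(C)C)C[C@H](C(C)C)C(CC#CC(O[Si](C)(C)C(C)(C)C)/C=C(\C)CS(=O)(=O)c1ccccc1)OC(=O)C(C)(C)C
F2 | step 17 | dimethylsilyl ether of 22 | C1/C=C(/C)C(O[Si](C)(C)C(C)(C)C)C[C@H](C(C)C)C(O[SiH](C)C)CC#CC(O[Si](C)(C)C(C)(C)C)/C=C(\C)C1
F3 | step 17 | cyclic alkenylsiloxane (silicon on C4, oxygen on C2) | C1/C=C(/C)C(O[Si](C)(C)C(C)(C)C)C[C@H](C(C)C)C2C/C([Si](C)(C)O2)=C\C(O[Si](C)(C)C(C)(C)C)/C=C(\C)C1
F4 | step 17 | hydroxy alkenyl iodide (iodine on C4, free C2 hydroxyl) | C1/C=C(/C)C(O[Si](C)(C)C(C)(C)C)C[C@H](C(C)C)C(O)C/C(I)=C\C(O[Si](C)(C)C(C)(C)C)/C=C(\C)C1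
F5 | step 11 | iodoalkyne from 15 | CC(C)(C)[Si](C)(C)OC/C=C(/C)C(O[Si](C)(C)C(C)(C)C)C[C@H](C(C)C)C(CC#CI)OC(=O)C(C)(C)C
F6 | step 11 | (E)-3-methyl-4-(phenylsulfonyl)but-2-enal | O=C/C=C(\C)CS(=O)(=O)c1ccccc1
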